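The route rests on cutting the tridecyl side chain between C4′ and C5′ (C1′ sits on ring C5 of the furan-2(5H)-one, C13′ carries the acetate). Both carbons are plain primary CH2 groups in a heteroatom-free polymethylene run, so each can be unmasked from a carboxylic acid: a mixed Kolbe electrolysis joins 10-acetoxydecanoic acid and a butenolide-bearing pentanoic acid in one anodic, doubly decarboxylative radical coupling that delivers the complete C13 chain with the acetate in place. The precursor is the finished (R)-butenolide, built from methyl (R)-glycidate through a tetronic acid triflate and carbonylation, with the ring carboxyl masked as a benzyl ester and a 4-carboxybutyl arm at C5.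

Key step: step 7

Remark: the ring is numbered as furan-2(5H)-one (O1, C2=O, C3–Me, C4–CO2H, C5–H); by the CIP rules (O1 > C4 > C1′ > H) the given stereocentre is R, and methyl (R)-glycidate, 5-bromopent-1-ene and 10-hydroxydecanoic acid are taken as commercial.

Step 1
Reactants: 1 methyl (2R)-oxirane-2-carboxylate; 2 5-bromopent-1-ene
Product: 5 methyl (2R)-2-(propanoyloxy)oct-7-enoate, via pent-4-enylmagnesium bromide 3 (not isolated), via bromomagnesium alkoxide 4 (not isolated)
Conditions: Mg, THF, rt; CuBr·SMe2 (10 mol%), THF, −78 °C, add 1, −78 → −30 °C; then (EtCO)2O, DMAP (cat.), −30 → 0 °C; aq. NH4Cl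
Reagents that add atoms: propanoic anhydride CCC(=O)OC(=O)CC
Why: Copper-catalysed Grignard opening (SN2) of the glycidic ester at the unsubstituted C3 is faster than ester addition at low temperature and leaves the C2 stereocentre of the chiral-pool epoxide untouched (R retained), and the magnesium alkoxide is then O-acylated in the same flask by the anhydride.

Step 2
Reactants: 5 methyl (2R)-2-(propanoyloxy)oct-7-enoate
Product: 6 (5R)-5-(hex-5-en-1-yl)-4-hydroxy-3-methylfuran-2(5H)-one
Conditions: LiHMDS (2.3 equiv), THF, −78 → 0 °C; then 1 M HCl
Reagents that add atoms: none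
Why: Dieckmann (intramolecular Claisen) condensation, in which kinetic deprotonation of the propanoate CH2 and 5-exo-trig attack on the neighbouring methyl ester should give the 3-methyltetronic acid; the C–H at the stereocentre is not removed at −78 °C and the product rests as its tetronate anion, so the R configuration should be retained.

Step 3
Reactants: 6 (5R)-5-(hex-5-en-1-yl)-4-hydroxy-3-methylfuran-2(5H)-one
Product: 7 (2R)-2-(hex-5-en-1-yl)-4-methyl-5-oxo-2,5-dihydrofuran-3-yl trifluoromethanesulfonate
Conditions: Tf2O, iPr2NEt, CH2Cl2, −78 °C
Reagents that add atoms: trifluoromethanesulfonic anhydride O=S(=O)(OS(=O)(=O)C(F)(F)F)C(F)(F)F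
Why: O-Sulfonylation of the acidic C4 enol of the tetronic acid (a vinylogous carboxylic acid) at low temperature should give the enol triflate without touching C5 (enol triflate formation).

Step 4
Reactants: 7 (2R)-2-(hex-5-en-1-yl)-4-methyl-5-oxo-2,5-dihydrofuran-3-yl trifluoromethanesulfonate
Product: 8 benzyl (2R)-2-(hex-5-en-1-yl)-4-methyl-5-oxo-2,5-dihydrofuran-3-carboxylate
Conditions: Pd(OAc)2 (5 mol%), dppf (6 mol%), CO (1 atm), BnOH, Et3N, DMF, 50 °C
Reagents that add atoms: carbon monoxide [C-]#[O+]; benzyl alcohol OCc1ccccc1
Why: Palladium-catalysed alkoxycarbonylation, in which oxidative addition of Pd(0) into the electron-poor enol triflate, CO insertion and benzyl alcoholysis of the acyl–palladium species place the ester carbon on C4 without affecting C5 or the remote terminal alkene.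

Step 5
Reactants: 8 benzyl (2R)-2-(hex-5-en-1-yl)-4-methyl-5-oxo-2,5-dihydrofuran-3-carboxylate
Product: 9 5-[(2R)-3-(benzyloxycarbonyl)-4-methyl-5-oxo-2,5-dihydrofuran-2-yl]pentanoic acid
Conditions: RuCl3·xH2O (3 mol%), NaIO4 (4.2 equiv), MeCN/EtOAc/H2O, 0 °C → rt
Reagents that add atoms: sodium periodate [Na+].[O-]I(=O)(=O)=O; water O
Why: Ruthenium tetroxide oxidative cleavage (Sharpless RuCl3/NaIO4) should convert the electron-rich monosubstituted alkene into the carboxylic acid with loss of one carbon, while the tetrasubstituted, doubly acceptor-substituted butenolide alkene and the benzyl ester react far more slowly.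

Step 6
Reactants: 10 10-hydroxydecanoic acid
Product: 12 10-acetoxydecanoic acid, via acetic 10-acetoxydecanoic anhydride 11 (not isolated)
Conditions: Ac2O (2.5 equiv), pyridine, DMAP (cat.), CH2Cl2, rt; then H2O/THF, rt
Reagents that add atoms: acetic anhydride CC(=O)OC(C)=O; water O
Why: DMAP-catalysed O-acetylation of the primary alcohol also converts the carboxyl group into the mixed anhydride, which the aqueous stir hydrolyses back to the free acid while the alkyl acetate survives.

Step 7
Reactants: 9 5-[(2R)-3-(benzyloxycarbonyl)-4-methyl-5-oxo-2,5-dihydrofuran-2-yl]pentanoic acid; 12 10-acetoxydecanoic acid (6 equiv)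
Product: 13 benzyl (2R)-2-(13-acetoxytridecyl)-4-methyl-5-oxo-2,5-dihydrofuran-3-carboxylate
Conditions: undivided cell, smooth Pt anode and cathode, KOH (5 mol% of total acid), MeOH, 25–35 °C, constant current ca. 150 mA cm−2, stopped when the electrolyte reaches pH ca. 7.5
Reagents that add atoms: none
Why: Anodic one-electron oxidation of the two alkanoates at platinum gives acyloxy radicals that lose CO2 at once to the primary 9-acetoxynonyl and 4-(butenolid-5-yl)butyl radicals, which recombine in the dense radical layer at the electrode to forge C4′–C5′, while hydrogen is evolved at the cathode. The closest known reaction type is the mixed (crossed) Kolbe electrolysis long used to assemble long-chain fatty acid and pheromone skeletons from two ω-functionalised acids. No ring is closed and no stereocentre is created; the C5 stereocentre lies four carbons from the radical site and should be carried through unchanged in the weakly acidic, carboxylate-buffered medium. The step needs cross- rather than homo-coupling, which is secured statistically by the six-fold excess of the cheap acid 12, the symmetrical 1,18-diacetoxyoctadecane being non-polar and easy to remove. It also needs one-electron (radical) rather than two-electron (Hofer–Moest carbocation) behaviour and a single oxidisable carboxylate per partner, which the unbranched primary radicals without α-heteroatoms, the high current density and the benzyl ester mask on the ring acid secure. 6-exo cyclisation onto the tetrasubstituted butenolide alkene and 1,5-hydrogen transfer from C5–H are expected to be much slower than radical–radical coupling at the electrode surface.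

Step 8
Reactants: 13 benzyl (2R)-2-(13-acetoxytridecyl)-4-methyl-5-oxo-2,5-dihydrofuran-3-carboxylate
Product: 14 (2R)-2-(13-acetoxytridecyl)-4-methyl-5-oxo-2,5-dihydrofuran-3-carboxylic acid
Conditions: H2 (1 atm), 10% Pd/C, EtOAc, rt, stopped after uptake of 1 equiv H2
Reagents that add atoms: none
Why: Catalytic hydrogenolysis of the benzylic C–O bond of a benzyl ester is much faster than hydrogenation of the hindered tetrasubstituted butenolide alkene, so the acid should be released with acetate, lactone and C5 stereocentre intact.

Compound list
1 | methyl (2R)-oxirane-2-carboxylate (methyl (R)-glycidate) | COC(=O)[C@H]1CO1 | starting material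
2 | 5-bromopent-1-ene | C=CCCCBr | starting material
3 | pent-4-en-1-ylmagnesium bromide | C=CCCC[Mg]Br | intermediate
4 | bromomagnesium alkoxide of methyl (2R)-2-hydroxyoct-7-enoate | C=CCCCC[C@@H](O[Mg]Br)C(=O)OC | intermediate
5 | methyl (2R)-2-(propanoyloxy)oct-7-enoate | C=CCCCC[C@@H](OC(=O)CC)C(=O)OC | intermediate
6 | (5R)-5-(hex-5-en-1-yl)-4-hydroxy-3-methylfuran-2(5H)-one | C=CCCCC[C@H]1OC(=O)C(C)=C1O | intermediate
7 | (2R)-2-(hex-5-en-1-yl)-4-methyl-5-oxo-2,5-dihydrofuran-3-yl trifluoromethanesulfonate | C=CCCCC[C@H]1OC(=O)C(C)=C1OS(=O)(=O)C(F)(F)F | intermediate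
8 | benzyl (2R)-2-(hex-5-en-1-yl)-4-methyl-5-oxo-2,5-dihydrofuran-3-carboxylate | C=CCCCC[C@H]1OC(=O)C(C)=C1C(=O)OCc1ccccc1 | intermediate
9 | 5-[(2R)-3-(benzyloxycarbonyl)-4-methyl-5-oxo-2,5-dihydrofuran-2-yl]pentanoic acid | OC(=O)CCCC[C@H]1OC(=O)C(C)=C1C(=O)OCc1ccccc1 | intermediate
10 | 10-hydroxydecanoic acid | OCCCCCCCCCC(=O)O | starting material
11 | acetic 10-acetoxydecanoic anhydride | CC(=O)OCCCCCCCCCC(=O)OC(C)=O | intermediate
12 | 10-acetoxydecanoic acid | CC(=O)OCCCCCCCCCC(=O)O | intermediate
13 | benzyl (2R)-2-(13-acetoxytridecyl)-4-methyl-5-oxo-2,5-dihydrofuran-3-carboxylate | CC(=O)OCCCCCCCCCCCCC[C@H]1OC(=O)C(C)=C1C(=O)OCc1ccccc1 | intermediate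
14 | (2R)-2-(13-acetoxytridecyl)-4-methyl-5-oxo-2,5-dihydrofuran-3-carboxylic acid | CC(=O)OCCCCCCCCCCCCC[C@H]1OC(=O)C(C)=C1C(=O)O | target

Total step count: 8
Longest linear sequence: 7 (steps 1–5, 7, 8)

Steps most likely to fail

1. Step 7 (mixed Kolbe electrolysis). The two radicals may pair with themselves rather than with each other. The butenolide-bearing radical may also rearrange by hydrogen transfer or cyclisation before it meets a partner, and the acetate may be methanolysed if the electrolyte turns basic towards the end. The fallback sets out from 9 and 12 and comes back to the route at 13. Each acid is condensed with N-hydroxyphthalimide (N,N'-diisopropylcarbodiimide, DMAP cat., CH2Cl2) to give 1,3-dioxoisoindolin-2-yl 5-[(2R)-3-(benzyloxycarbonyl)-4-methyl-5-oxo-2,5-dihydrofuran-2-yl]pentanoate F1 and 1,3-dioxoisoindolin-2-yl 10-acetoxydecanoate F2. The two redox-active esters are then joined by nickel-catalysed reductive doubly decarboxylative cross-coupling (NiCl2·glyme, terpyridine ligand, AgNO3 additive, DMF, cathodic reduction at RVC with a sacrificial Mg anode, F2 in three-fold excess). Here the alkyl radicals are captured by nickel and coupled by reductive elimination, so the union no longer depends on two free radicals meeting, and no methanol or base is present.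

2. Step 4 (carbonylation of the enol triflate). Benzyl alcohol or the amine may cleave the vinylogous acyl triflate at sulfur or at C4 faster than palladium inserts, returning the tetronic acid or giving a 4-benzyloxy butenolide. The fallback sets out from 6 and comes back to the route at 8. The tetronic acid is converted with oxalyl bromide and catalytic DMF in CH2Cl2 into (5R)-4-bromo-5-(hex-5-en-1-yl)-3-methylfuran-2(5H)-one F3. This vinyl bromide has no sulfonyl group to attack and should tolerate alcohol and amine. It is then carbonylated (Pd(OAc)2, Xantphos, CO, BnOH, Et3N, toluene, 80 °C) to 8.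

3. Step 8 (hydrogenolysis). The catalyst may go on to saturate the butenolide C3=C4 bond or cleave the allylic C5–O bond once the benzyl group is gone. The fallback sets out from 13 and comes back to the route at 14, and it makes no new compound (F0). The benzyl ester is cleaved non-reductively with AlCl3 and anisole in CH2Cl2/MeNO2 at −20 → 0 °C. This is a Lewis-acid benzyl transfer to the arene that leaves the alkene untouched and should spare the acetate and lactone at low temperature.

Further compounds
F1 | step 7 | 1,3-dioxoisoindolin-2-yl 5-[(2R)-3-(benzyloxycarbonyl)-4-methyl-5-oxo-2,5-dihydrofuran-2-yl]pentanoate | O=C(CCCC[C@H]1OC(=O)C(C)=C1C(=O)OCc1ccccc1)ON1C(=O)c2ccccc2C1=O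
F2 | step 7 | 1,3-dioxoisoindolin-2-yl 10-acetoxydecanoate | CC(=O)OCCCCCCCCCC(=O)ON1C(=O)c2ccccc2C1=O
F3 | step 4 | (5R)-4-bromo-5-(hex-5-en-1-yl)-3-methylfuran-2(5H)-one | C=CCCCC[C@H]1OC(=O)C(C)=C1Br
F0 | step 8 | none | none
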